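## Retrosynthetic overview

1. Kuwanon J ⇐ its octakis-MOM ether. The chalcone C=C comes from a late Claisen–Schmidt aldol condensation of a core aryl methyl ketone with 2,4-bis(methoxymethoxy)benzaldehyde; the aroyl C=O comes from oxidation of a silyl-protected carbinol.
2. The C1(CH3)=C2 olefin ⇐ enol triflate + MeMgBr ⇐ regiodefined enolate from conjugate reduction of a 3-aryl-cyclohex-2-enone (the hydride sets C3 cis to C4).
3. The 3-aryl enone ⇐ 1,2-addition of a C2-lithiated resorcinol bis-MOM ether to a 5,6-disubstituted cyclohex-2-enone, then oxidative 1,3-carbonyl transposition.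
4. The C4–C(aroyl) bond ⇐ intermolecular aldol addition of the kinetic enolate of (S)-5-arylcyclohex-2-enone to 3,5-bis(methoxymethoxy)-4-prenylbenzaldehyde (sets C4 trans to C5).
5. (S)-5-Arylcyclohex-2-enone ⇐ organocatalytic asymmetric Michael addition of allyl acetoacetate to a cinnamaldehyde, then decarboxylative intramolecular aldol condensation. This cyclohexene is the only ring that is built; the four benzene rings are bought.

## Assumptions and abbreviations

- Assumption: the SMILES is authoritative. The aroyl ring is 3,5-dihydroxy-4-prenylphenyl, and the cyclohexene, numbered C1(CH3)=C2–C3(aryl)–C4(aroyl)–C5(aryl)–C6, is 3S,4R,5S (3,4-cis, 4,5-trans).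
- Convention: carbinol centres that are oxidised later (the two side-chain CH–O carbons and the tertiary carbinol made by the aryllithium addition) are carried as inconsequential epimer mixtures and left undefined in names and SMILES.
- From the 3-aryl enone onwards the core compounds use the target ring numbering given above.
- MOM = CH2OCH3; TES = SiEt3; TBS = Si(t-Bu)Me2; ArB = 2,4-bis(methoxymethoxy)phenyl; ArP = 3,5-bis(methoxymethoxy)-4-(3-methylbut-2-en-1-yl)phenyl; ArA = 2,6-bis(methoxymethoxy)phenyl carrying the named group at its position 3.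

## Route

Step 1
Reactants: 1 2,4-dihydroxybenzaldehyde
Product: 2 2,4-bis(methoxymethoxy)benzaldehyde
Conditions: NaH (2.4 equiv), MOMCl (2.4 equiv), DMF, 0 °C to rt
Reagents that add atoms: chloromethyl methyl ether, COCCl
Why: Williamson-type O-alkylation of both sodium phenoxides gives the bis-MOM ether, stable to all later organometallic steps.

Step 2
Reactants: 2 2,4-bis(methoxymethoxy)benzaldehyde
Product: 3 (E)-3-[2,4-bis(methoxymethoxy)phenyl]prop-2-enal
Conditions: Ph3P=CHCHO (1.1 equiv), toluene, 80 °C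
Reagents that add atoms: (triphenylphosphoranylidene)acetaldehyde, O=CC=P(c1ccccc1)(c1ccccc1)c1ccccc1
Why: Wittig olefination with a stabilised ylide gives the (E)-enal selectively.

Step 3
Reactants: 3 (E)-3-[2,4-bis(methoxymethoxy)phenyl]prop-2-enal; 4 allyl acetoacetate
Product: 7 (5S)-5-[2,4-bis(methoxymethoxy)phenyl]cyclohex-2-en-1-one, via Michael adduct 5 (not isolated), via keto-aldehyde 6 (not isolated)
Conditions: (R)-2-{bis[3,5-bis(trifluoromethyl)phenyl](trimethylsilyloxy)methyl}pyrrolidine (10 mol%), PhCO2H (10 mol%), toluene, rt; then Pd(PPh3)4 (3 mol%), morpholine (1.2 equiv), THF, rt; then AcOH (2 equiv), 50 °C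
Reagents that add atoms: none
Why: Iminium-catalysed asymmetric Michael addition, in which the (R)-diarylprolinol silyl ether shields one face of the (E)-iminium ion so the ketoester adds to give the 3S adduct (the (S)-catalyst gives the opposite sense with cinnamaldehydes), followed by Pd(PPh3)4-mediated deallylation–decarboxylation and an intramolecular aldol condensation whose only six-membered mode is methyl ketone onto aldehyde.

Step 4
Reactants: 2 2,4-bis(methoxymethoxy)benzaldehyde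
Product: 8 1-[2,4-bis(methoxymethoxy)phenyl]ethan-1-ol (racemic)
Conditions: MeMgBr (1.2 equiv), THF, 0 °C; H2O
Reagents that add atoms: methylmagnesium bromide, C[Mg]Br
Why: Grignard addition to the aldehyde gives the secondary alcohol that serves as a masked acetyl group.

Step 5
Reactants: 8 1-[2,4-bis(methoxymethoxy)phenyl]ethan-1-ol
Product: 9 {1-[2,4-bis(methoxymethoxy)phenyl]ethoxy}triethylsilane (racemic)
Conditions: Et3SiCl (1.2 equiv), imidazole (2 equiv), DMF, rt
Reagents that add atoms: chlorotriethylsilane, CC[Si](Cl)(CC)CC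
Why: Silylation gives a TES ether that survives organolithium chemistry and can later be removed selectively in the presence of a hindered TBS ether.

Step 6
Reactants: 10 methyl 3,5-dihydroxybenzoate
Product: 11 methyl 3,5-bis(methoxymethoxy)benzoate
Conditions: NaH (2.3 equiv), MOMCl (2.3 equiv), DMF, 0 °C to rt
Reagents that add atoms: chloromethyl methyl ether, COCCl
Why: O-alkylation of both phenoxides installs the two MOM groups that later direct lithiation to the carbon between them.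

Step 7
Reactants: 11 methyl 3,5-bis(methoxymethoxy)benzoate
Product: 12 [3,5-bis(methoxymethoxy)phenyl]methanol
Conditions: LiAlH4 (1.0 equiv), THF, 0 °C; H2O
Reagents that add atoms: none
Why: Hydride reduction of the ester to the benzylic alcohol removes the group that would be attacked by n-BuLi.

Step 8
Reactants: 12 [3,5-bis(methoxymethoxy)phenyl]methanol
Product: 14 [3,5-bis(methoxymethoxy)-4-(3-methylbut-2-en-1-yl)phenyl]methanol, via dilithio species 13 (not isolated)
Conditions: n-BuLi (2.2 equiv), THF, 0 °C, 1 h; then CuBr·SMe2 (10 mol%), prenyl bromide (1.1 equiv), −78 °C to rt; H2O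
Reagents that add atoms: 1-bromo-3-methylbut-2-ene, CC(C)=CCBr
Why: Directed ortho-metalation occurs at the carbon flanked by both OMOM groups (the alkoxide is formed first), and CuBr·SMe2-assisted SN2 allylation gives the linear prenyl arene.

Step 9
Reactants: 14 [3,5-bis(methoxymethoxy)-4-(3-methylbut-2-en-1-yl)phenyl]methanol
Product: 15 3,5-bis(methoxymethoxy)-4-(3-methylbut-2-en-1-yl)benzaldehyde
Conditions: MnO2 (10 equiv), CH2Cl2, rt
Reagents that add atoms: none
Why: Chemoselective oxidation of the benzylic alcohol to the aldehyde leaves the prenyl olefin and the MOM ethers untouched.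

Step 10
Reactants: 7 (5S)-5-[2,4-bis(methoxymethoxy)phenyl]cyclohex-2-en-1-one; 15 3,5-bis(methoxymethoxy)-4-(3-methylbut-2-en-1-yl)benzaldehyde
Product: 17 (5S,6S)-5-ArB-6-[ArP(hydroxy)methyl]cyclohex-2-en-1-one (5,6-trans), via lithium dienolate 16 (not isolated)
Conditions: LiN(i-Pr)2 (1.1 equiv), THF, −78 °C, 30 min; then 15 (1.2 equiv), −78 °C, 20 min; AcOH (1.2 equiv) at −78 °C
Reagents that add atoms: none
Why: Kinetic α′-deprotonation gives the cross-conjugated lithium dienolate, which undergoes intermolecular aldol addition on the face anti to the adjacent C5 aryl group, setting the future C4 trans to C5 (also the thermodynamic arrangement).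

Step 11
Reactants: 17 (5S,6S)-5-ArB-6-[ArP(hydroxy)methyl]cyclohex-2-en-1-one
Product: 18 (5S,6S)-5-ArB-6-[ArP(tert-butyldimethylsilyloxy)methyl]cyclohex-2-en-1-one
Conditions: t-BuMe2SiOTf (1.5 equiv), 2,6-lutidine (3 equiv), CH2Cl2, −78 °C
Reagents that add atoms: tert-butyldimethylsilyl trifluoromethanesulfonate, CC(C)(C)[Si](C)(C)OS(=O)(=O)C(F)(F)F
Why: Low-temperature silylation of the aldol hydroxyl blocks retro-aldol cleavage and removes the acidic OH before the organolithium step.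

Step 12
Reactants: 18 (5S,6S)-5-ArB-6-[ArP(tert-butyldimethylsilyloxy)methyl]cyclohex-2-en-1-one; 9 {1-[2,4-bis(methoxymethoxy)phenyl]ethoxy}triethylsilane
Product: 20 (5S,6S)-1-{ArA with 3-[1-(triethylsilyloxy)ethyl]}-5-ArB-6-[ArP(tert-butyldimethylsilyloxy)methyl]cyclohex-2-en-1-ol (C1 epimers), via aryllithium 19 (not isolated)
Conditions: 9 (1.6 equiv), n-BuLi (1.5 equiv), THF, 0 °C, 1 h; then 18, −78 to −30 °C; H2O
Reagents that add atoms: none
Why: Directed ortho-metalation of 9 between its two OMOM groups gives an aryllithium that adds 1,2 to the enone carbonyl; the new carbinol centre is erased in the next step.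

Step 13
Reactants: 20 tertiary allylic alcohol from step 12
Product: 21 (4R,5S)-3-{ArA with 3-[1-(triethylsilyloxy)ethyl]}-5-ArB-4-[ArP(tert-butyldimethylsilyloxy)methyl]cyclohex-2-en-1-one (4,5-trans)
Conditions: [C5H5NH][CrO3Cl] (pyridinium chlorochromate, 3 equiv), 4 Å molecular sieves, CH2Cl2, rt
Reagents that add atoms: pyridinium chlorochromate, [O-][Cr](=O)(=O)Cl.c1cc[nH+]cc1
Why: Dauben–Babler oxidative 1,3-transposition (the tertiary allylic chromate ester undergoes a [3,3] shift and is oxidised) moves the carbonyl to C1 and places the aryl group on the enone β-carbon C3 without touching C4 or C5.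

Step 14
Reactants: 21 3-aryl enone from step 13
Product: 22 (3R,4R,5S)-dimethylphenylsilyl enol ether, C1(OSiMe2Ph)=C2, with 3-{ArA with 3-[1-(triethylsilyloxy)ethyl]}, 4-[ArP(tert-butyldimethylsilyloxy)methyl], 5-ArB (3,4-cis, 4,5-trans)
Conditions: [(Ph3P)CuH]6 (5 mol% Cu), PhMe2SiH (1.5 equiv), toluene, rt
Reagents that add atoms: dimethylphenylsilane, C[SiH](C)c1ccccc1
Why: CuH-catalysed conjugate reduction (1,4-hydrosilylation) delivers hydride to C3 on the face anti to the C4 side chain, which A(1,2) strain with the C3 aryl holds pseudoaxial, giving the 3,4-cis relationship and a regiodefined C1=C2 silyl enol ether.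

Step 15
Reactants: 22 silyl enol ether from step 14
Product: 24 (3R,4R,5S)-cyclohex-1-en-1-yl triflate (C1(OTf)=C2) carrying the 3-/4-/5-substituents of 22, via lithium enolate 23 (not isolated)
Conditions: MeLi (1.1 equiv), THF, 0 °C, 1 h; then PhNTf2 (1.3 equiv), −78 to 0 °C; H2O
Reagents that add atoms: N-phenylbis(trifluoromethanesulfonimide), O=S(=O)(N(c1ccccc1)S(=O)(=O)C(F)(F)F)C(F)(F)F
Why: Si–O cleavage by MeLi releases the regiodefined lithium enolate, which is O-sulfonylated before it can equilibrate (McMurry–Scott enol triflate formation).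

Step 16
Reactants: 24 enol triflate from step 15
Product: 25 (3S,4R,5S)-1-methylcyclohex-1-ene with 3-{ArA with 3-[1-(triethylsilyloxy)ethyl]}, 4-[ArP(tert-butyldimethylsilyloxy)methyl], 5-ArB
Conditions: MeMgBr (1.5 equiv), Fe(acac)3 (5 mol%), THF/NMP, −30 to 0 °C
Reagents that add atoms: methylmagnesium bromide, C[Mg]Br
Why: Fe(acac)3-catalysed Kumada-type cross-coupling replaces OTf by CH3 with the C1=C2 double bond fixed in position.

Step 17
Reactants: 25 methylcyclohexene from step 16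
Product: 26 (3S,4R,5S)-core alcohol: as 25 but with ArA carrying 3-(1-hydroxyethyl)
Conditions: HF·pyridine, pyridine, THF, 0 °C
Reagents that add atoms: none
Why: Buffered fluoride desilylation removes the less hindered TES ether selectively, leaving the flanked secondary TBS ether and the MOM ethers intact.

Step 18
Reactants: 26 core alcohol from step 17
Product: 27 (3S,4R,5S)-core methyl ketone: as 25 but with ArA carrying 3-acetyl
Conditions: Dess–Martin periodinane (1.5 equiv), CH2Cl2, rt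
Reagents that add atoms: none
Why: Dess–Martin oxidation converts the benzylic alcohol (both epimers) into the aryl methyl ketone under neutral conditions.

Step 19
Reactants: 27 core methyl ketone from step 18; 2 2,4-bis(methoxymethoxy)benzaldehyde
Product: 29 (3S,4R,5S)-core chalcone: as 25 but with ArA carrying 3-[(E)-3-ArB-prop-2-enoyl], via aldol adduct 28 (not isolated)
Conditions: 2 (1.5 equiv), KOH (50% aq.), EtOH/THF, rt, 24–48 h
Reagents that add atoms: none
Why: Claisen–Schmidt aldol condensation gives the (E)-enone, and because C4 still carries a silyl-protected carbinol rather than a ketone there is no base-epimerisable ring stereocentre.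

Step 20
Reactants: 29 core chalcone from step 19
Product: 30 (3S,4R,5S)-chalcone carbinol: as 29 but with 4-[ArP(hydroxy)methyl]
Conditions: HF·pyridine (excess), THF, rt
Reagents that add atoms: none
Why: Fluoride-mediated cleavage of the remaining TBS ether under mildly acidic, non-basic conditions leaves the enone and the MOM ethers untouched.

Step 21
Reactants: 30 chalcone carbinol from step 20
Product: 31 (3S,4R,5S)-octakis-O-(methoxymethyl)kuwanon J
Conditions: Dess–Martin periodinane (1.5 equiv), CH2Cl2, rt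
Reagents that add atoms: none
Why: Dess–Martin oxidation of the hindered benzylic alcohol gives the aroyl ketone under neutral conditions that do not enolise the new α-stereocentre C4.

Step 22
Reactants: 31 octakis-O-(methoxymethyl)kuwanon J
Product: 32 kuwanon J
Conditions: 3 M aq. HCl, MeOH/THF, 40 °C
Reagents that add atoms: none
Why: Acid-catalysed acetal exchange with methanol removes all eight aryl MOM groups; conditions of this strength are used for prenylated chalcones without chroman or flavanone formation.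

## Compound list

1 | 2,4-dihydroxybenzaldehyde | O=Cc1ccc(O)cc1O | starting material
2 | 2,4-bis(methoxymethoxy)benzaldehyde | O=Cc1ccc(OCOC)cc1OCOC | intermediate
3 | (E)-3-[2,4-bis(methoxymethoxy)phenyl]prop-2-enal | O=C/C=C/c1ccc(OCOC)cc1OCOC | intermediate
4 | allyl acetoacetate (prop-2-en-1-yl 3-oxobutanoate) | CC(=O)CC(=O)OCC=C | starting material
5 | allyl (3S)-2-acetyl-3-[2,4-bis(methoxymethoxy)phenyl]-5-oxopentanoate (C2 epimers; in equilibrium with cyclic aldol forms) | CC(=O)C(C(=O)OCC=C)[C@H](CC=O)c1ccc(OCOC)cc1OCOC | intermediate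
6 | (3S)-3-[2,4-bis(methoxymethoxy)phenyl]-5-oxohexanal | CC(=O)C[C@H](CC=O)c1ccc(OCOC)cc1OCOC | intermediate
7 | (5S)-5-[2,4-bis(methoxymethoxy)phenyl]cyclohex-2-en-1-one | O=C1C=CC[C@H](c2ccc(OCOC)cc2OCOC)C1 | intermediate
8 | 1-[2,4-bis(methoxymethoxy)phenyl]ethan-1-ol (racemic) | CC(O)c1ccc(OCOC)cc1OCOC | intermediate
9 | {1-[2,4-bis(methoxymethoxy)phenyl]ethoxy}triethylsilane (racemic) | CC[Si](CC)(CC)OC(C)c1ccc(OCOC)cc1OCOC | intermediate
10 | methyl 3,5-dihydroxybenzoate | COC(=O)c1cc(O)cc(O)c1 | starting material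
11 | methyl 3,5-bis(methoxymethoxy)benzoate | COC(=O)c1cc(OCOC)cc(OCOC)c1 | intermediate
12 | [3,5-bis(methoxymethoxy)phenyl]methanol | OCc1cc(OCOC)cc(OCOC)c1 | intermediate
13 | lithium [4-lithio-3,5-bis(methoxymethoxy)phenyl]methanolate | [Li]OCc1cc(OCOC)c([Li])c(OCOC)c1 | intermediate
14 | [3,5-bis(methoxymethoxy)-4-(3-methylbut-2-en-1-yl)phenyl]methanol | CC(C)=CCc1c(OCOC)cc(CO)cc1OCOC | intermediate
15 | 3,5-bis(methoxymethoxy)-4-(3-methylbut-2-en-1-yl)benzaldehyde | CC(C)=CCc1c(OCOC)cc(C=O)cc1OCOC | intermediate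
16 | lithium cross-conjugated dienolate of 7 (O–C1=C6, C2=C3; aryl-bearing centre as in 7) | [Li]OC1=C[C@@H](c2ccc(OCOC)cc2OCOC)CC=C1 | intermediate
17 | (5S,6S)-5-ArB-6-[ArP(hydroxy)methyl]cyclohex-2-en-1-one (5,6-trans; carbinol epimers) | OC(c1cc(OCOC)c(CC=C(C)C)c(OCOC)c1)[C@H]2C(=O)C=CC[C@@H]2c1ccc(OCOC)cc1OCOC | intermediate
18 | (5S,6S)-5-ArB-6-[ArP(tert-butyldimethylsilyloxy)methyl]cyclohex-2-en-1-one | CC(C)(C)[Si](C)(C)OC(c1cc(OCOC)c(CC=C(C)C)c(OCOC)c1)[C@H]2C(=O)C=CC[C@@H]2c1ccc(OCOC)cc1OCOC | intermediate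
19 | {1-[3-lithio-2,4-bis(methoxymethoxy)phenyl]ethoxy}triethylsilane | CC[Si](CC)(CC)OC(C)c1ccc(OCOC)c([Li])c1OCOC | intermediate
20 | (5S,6S)-1-{2,6-bis(methoxymethoxy)-3-[1-(triethylsilyloxy)ethyl]phenyl}-5-ArB-6-[ArP(tert-butyldimethylsilyloxy)methyl]cyclohex-2-en-1-ol (C1 epimers) | CC(C)(C)[Si](C)(C)OC(c1cc(OCOC)c(CC=C(C)C)c(OCOC)c1)[C@H]2C(O)(c3c(OCOC)ccc(C(C)O[Si](CC)(CC)CC)c3OCOC)C=CC[C@@H]2c1ccc(OCOC)cc1OCOC | intermediate
21 | (4R,5S)-3-{2,6-bis(methoxymethoxy)-3-[1-(triethylsilyloxy)ethyl]phenyl}-5-ArB-4-[ArP(tert-butyldimethylsilyloxy)methyl]cyclohex-2-en-1-one (4,5-trans) | CC(C)(C)[Si](C)(C)OC(c1cc(OCOC)c(CC=C(C)C)c(OCOC)c1)[C@H]2C(c3c(OCOC)ccc(C(C)O[Si](CC)(CC)CC)c3OCOC)=CC(=O)C[C@@H]2c1ccc(OCOC)cc1OCOC | intermediate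
22 | (3R,4R,5S)-1-(dimethylphenylsilyloxy)cyclohex-1-ene with 3-{2,6-bis(methoxymethoxy)-3-[1-(triethylsilyloxy)ethyl]phenyl}, 4-[ArP(tert-butyldimethylsilyloxy)methyl], 5-ArB (3,4-cis, 4,5-trans) | CC(C)(C)[Si](C)(C)OC(c1cc(OCOC)c(CC=C(C)C)c(OCOC)c1)[C@H]2[C@@H](c3c(OCOC)ccc(C(C)O[Si](CC)(CC)CC)c3OCOC)C=C(O[Si](C)(C)c3ccccc3)C[C@@H]2c1ccc(OCOC)cc1OCOC | intermediate
23 | lithium enolate corresponding to 22 (O–C1=C2) | CC(C)(C)[Si](C)(C)OC(c1cc(OCOC)c(CC=C(C)C)c(OCOC)c1)[C@H]2[C@@H](c3c(OCOC)ccc(C(C)O[Si](CC)(CC)CC)c3OCOC)C=C(O[Li])C[C@@H]2c1ccc(OCOC)cc1OCOC | intermediate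
24 | (3R,4R,5S)-cyclohex-1-en-1-yl trifluoromethanesulfonate with the 3-, 4- and 5-substituents of 22 | CC(C)(C)[Si](C)(C)OC(c1cc(OCOC)c(CC=C(C)C)c(OCOC)c1)[C@H]2[C@@H](c3c(OCOC)ccc(C(C)O[Si](CC)(CC)CC)c3OCOC)C=C(OS(=O)(=O)C(F)(F)F)C[C@@H]2c1ccc(OCOC)cc1OCOC | intermediate
25 | (3S,4R,5S)-1-methylcyclohex-1-ene with 3-{2,6-bis(methoxymethoxy)-3-[1-(triethylsilyloxy)ethyl]phenyl}, 4-[ArP(tert-butyldimethylsilyloxy)methyl], 5-ArB | CC(C)(C)[Si](C)(C)OC(c1cc(OCOC)c(CC=C(C)C)c(OCOC)c1)[C@H]2[C@@H](c3c(OCOC)ccc(C(C)O[Si](CC)(CC)CC)c3OCOC)C=C(C)C[C@@H]2c1ccc(OCOC)cc1OCOC | intermediate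
26 | as 25, with the C3 aryl group = 3-(1-hydroxyethyl)-2,6-bis(methoxymethoxy)phenyl | CC(C)(C)[Si](C)(C)OC(c1cc(OCOC)c(CC=C(C)C)c(OCOC)c1)[C@H]2[C@@H](c3c(OCOC)ccc(C(C)O)c3OCOC)C=C(C)C[C@@H]2c1ccc(OCOC)cc1OCOC | intermediate
27 | as 25, with the C3 aryl group = 3-acetyl-2,6-bis(methoxymethoxy)phenyl | CC(C)(C)[Si](C)(C)OC(c1cc(OCOC)c(CC=C(C)C)c(OCOC)c1)[C@H]2[C@@H](c3c(OCOC)ccc(C(C)=O)c3OCOC)C=C(C)C[C@@H]2c1ccc(OCOC)cc1OCOC | intermediate
28 | as 25, with the C3 aryl group = 3-(3-ArB-3-hydroxypropanoyl)-2,6-bis(methoxymethoxy)phenyl (β-hydroxy ketone) | CC(C)(C)[Si](C)(C)OC(c1cc(OCOC)c(CC=C(C)C)c(OCOC)c1)[C@H]2[C@@H](c3c(OCOC)ccc(C(=O)CC(O)c4ccc(OCOC)cc4OCOC)c3OCOC)C=C(C)C[C@@H]2c1ccc(OCOC)cc1OCOC | intermediate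
29 | as 25, with the C3 aryl group = 3-[(E)-3-ArB-prop-2-enoyl]-2,6-bis(methoxymethoxy)phenyl (chalcone) | CC(C)(C)[Si](C)(C)OC(c1cc(OCOC)c(CC=C(C)C)c(OCOC)c1)[C@H]2[C@@H](c3c(OCOC)ccc(C(=O)/C=C/c4ccc(OCOC)cc4OCOC)c3OCOC)C=C(C)C[C@@H]2c1ccc(OCOC)cc1OCOC | intermediate
30 | as 29, with the C4 substituent = ArP(hydroxy)methyl | OC(c1cc(OCOC)c(CC=C(C)C)c(OCOC)c1)[C@H]2[C@@H](c3c(OCOC)ccc(C(=O)/C=C/c4ccc(OCOC)cc4OCOC)c3OCOC)C=C(C)C[C@@H]2c1ccc(OCOC)cc1OCOC | intermediate
31 | (3S,4R,5S)-octakis-O-(methoxymethyl)kuwanon J | CC(C)=CCc1c(OCOC)cc(C(=O)[C@H]2[C@@H](c3c(OCOC)ccc(C(=O)/C=C/c4ccc(OCOC)cc4OCOC)c3OCOC)C=C(C)C[C@@H]2c2ccc(OCOC)cc2OCOC)cc1OCOC | intermediate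
32 | kuwanon J | CC(C)=CCc1c(O)cc(C(=O)[C@H]2[C@@H](c3c(O)ccc(C(=O)/C=C/c4ccc(O)cc4O)c3O)C=C(C)C[C@@H]2c2ccc(O)cc2O)cc1O | target

## Step count and risk

Total steps: 22. Longest linear sequence: 17 steps (6, 7, 8, 9, then 10–22, from methyl 3,5-dihydroxybenzoate). The branch from 2,4-dihydroxybenzaldehyde through steps 1, 2, 3 and 10–22 is 16 steps.

The three steps most likely to fail:

Step 14. The β-carbon of enone 21 carries a di-ortho-substituted aryl group, so hydride delivery may be slow. Its facial selectivity also rests on the adjacent C4 side chain overriding the opposing 1,3-effect of the C5 aryl group.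

Step 12. A hindered 2,6-dialkoxyaryllithium must add to a ketone flanked by the bulky C4 side chain, so enolisation or no reaction is possible. The fallback sets out from 7 and reverses the order of the two bond formations. Aryllithium 19 is added to the unhindered ketone of 7 to give the tertiary allylic alcohol F1. Oxidation with [C5H5NH][CrO3Cl] transposes this to the 3-aryl enone F2. Soft enolisation (t-BuMe2SiOTf, Et3N, CH2Cl2) gives the extended silyl dienol ether F3. A vinylogous Mukaiyama aldol addition to aldehyde 15, catalysed by B(C6F5)3 (5 mol%, CH2Cl2, −78 °C), then bonds the γ-carbon C4 anti to the C5 aryl group. The silyl group passes to the new alkoxide oxygen, so the silyl ether forms directly and the route is rejoined at 21.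

Step 22. Eight MOM groups must be removed with protic acid next to a prenyl group flanked by two phenols (chroman formation), a 2′-hydroxychalcone (flavanone formation) and an enolisable C4 centre. The fallback sets out from 31 and avoids protic acid. Me3SiOTf with 2,2′-bipyridyl (CH2Cl2, 0 °C) converts the aryl MOM ethers directly into aryl silyl ethers, giving the octakis(trimethylsilyl) ether F4. This is hydrolysed with water in THF at rt and comes back to the route at 32.

## Further compounds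

F1 | step 12 | (5S)-1-{2,6-bis(methoxymethoxy)-3-[1-(triethylsilyloxy)ethyl]phenyl}-5-ArB-cyclohex-2-en-1-ol (C1 epimers) | OC1(c2c(OCOC)ccc(C(C)O[Si](CC)(CC)CC)c2OCOC)C=CC[C@H](c2ccc(OCOC)cc2OCOC)C1
F2 | step 12 | (5R)-3-{2,6-bis(methoxymethoxy)-3-[1-(triethylsilyloxy)ethyl]phenyl}-5-ArB-cyclohex-2-en-1-one (same spatial arrangement at C5 as in 7) | O=C1C=C(c2c(OCOC)ccc(C(C)O[Si](CC)(CC)CC)c2OCOC)C[C@@H](c2ccc(OCOC)cc2OCOC)C1
F3 | step 12 | (5S)-1-(tert-butyldimethylsilyloxy)-3-{2,6-bis(methoxymethoxy)-3-[1-(triethylsilyloxy)ethyl]phenyl}-5-ArB-cyclohexa-1,3-diene | CC(C)(C)[Si](C)(C)OC1=CC(c2c(OCOC)ccc(C(C)O[Si](CC)(CC)CC)c2OCOC)=C[C@@H](c2ccc(OCOC)cc2OCOC)C1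
F4 | step 22 | (3S,4R,5S)-octakis-O-(trimethylsilyl)kuwanon J | CC(C)=CCc1c(O[Si](C)(C)C)cc(C(=O)[C@H]2[C@@H](c3c(O[Si](C)(C)C)ccc(C(=O)/C=C/c4ccc(O[Si](C)(C)C)cc4O[Si](C)(C)C)c3O[Si](C)(C)C)C=C(C)C[C@@H]2c2ccc(O[Si](C)(C)C)cc2O[Si](C)(C)C)cc1O[Si](C)(C)C
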